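**Analysis of the target**

The target is a 20-membered diaryl ether macrocycle in which two benzene rings are joined once through an oxygen atom and once through an unbranched chain of twelve methylene groups. Ring A is a 1,3,5-trisubstituted arene: C1 carries a hydroxyl, C3 the chain, C5 the ether oxygen, and C2, C4 and C6 carry hydrogen. Ring B is bound to the ether oxygen at C1', has hydroxyls at C2' and C6' on both sides of that oxygen, and carries the chain at C4'. There is no stereocentre, and the long bridge should let both rings rotate, so nothing stereochemical has to be set. Both rings are electron-rich phenols, and the 2,6-dihydroxyphenyl ether of ring B is sensitive to oxidation under base, so the free hydroxyls are best released at the end. The difficulty is the C5–O–C1' bond: neither ring is activated for aromatic substitution, the ring B oxygen is flanked by two ortho oxygens, and the meta pattern of ring A cannot be reached by electrophilic substitution of a resorcinol. The strategy rests on the fact that ring A (oxygen at C1 and C5, alkyl at C3, hydrogen at C4) has the pattern of a folded tetraketide. Its C5 oxygen can therefore be attached to ring B while it is still the 4-oxygen of a 2-pyrone, and ring A can be made afterwards by an aldol closure of bond C3–C4.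

**Retrosynthetic reasoning**

Target 18 to dimethyl ether 17: the two O–CH3 bonds on ring B are cut last in the forward sense. The methyl groups come with the ring B building block, protect the oxidation-prone oxygens through every basic step, and a boron trihalide removes them without touching the diaryl ether.

Phenol 17 to acid 16: a carboxyl group is added back at C4 of ring A. This turns the alkylresorcinol into a 4-hydroxybenzoic acid with two ortho substituents. Such an acid is the direct product of a polyketide-type aldol, and it should lose carbon dioxide readily on heating.

Acid 16 to macrocyclic pyrone 14, through the open-chain carboxylate 15: ring A bond C3–C4 is cut (retro-aldol) and the carboxyl is closed back onto the C1 oxygen as a lactone. This is the only cut of ring A that leaves a chain with carbonyl groups at alternating carbons, which a 2-pyrone stores in stable form. The gain is that the unactivated aryl–O–aryl bond becomes the enol ether of a vinylogous ester, and the 20-membered ring becomes a 22-membered ring that the six-membered aldol contracts. The forward reaction has to open the lactone with hydroxide at its carbonyl, leave the aryloxy group where it is, and close C3–C4.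

Pyrone 14 to tosylate 12, through phenoxide 13: the bond between pyrone C4 and the ring B oxygen is cut. C4 is the electrophilic position of a 4-sulfonyloxy-2-pyrone, so the hindered phenoxide can be attached by addition–elimination without a metal. The large ring closes at a trigonal carbon with a heteroatom nucleophile, which is the least demanding way to close it. Releasing the phenoxide from its silyl ether with fluoride makes deprotection and ring closure one operation.

Tosylate 12 to hydroxypyrone 11: the S–O bond is cut. The 4-hydroxyl of 11 is a vinylogous acid and is the only group that an amine base ionises.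

Hydroxypyrone 11 to acid 7 and triacetic acid lactone 8: the bond between the methylene on pyrone C6 and the ketone carbon is cut. The forward reaction is the acylation of dianion 10 at its methyl carbon by acyl imidazolide 9. This joins all carbons of ring A (from 8) to the complete chain in one step.

Acid 7 to aldehyde 2 and phosphonium salt 4, through alkene 6: the benzylic C–C bond is cut as a Wittig olefination followed by hydrogenation. Ylide 5 from 4 supplies twelve carbons and the aldehyde carbon becomes the thirteenth, which gives exactly the twelve methylenes between the rings. Salt 4 comes from 12-bromododecanoic acid 3, and aldehyde 2 from syringaldehyde 1 by silylation of its phenol.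

**Alternatives that were turned down**

Alternative 1: Ring A would be cut at C1–C2 and C3–C4 into the ketene acetal diene A2, which already carries the ring B aryloxy group on its central carbon, and the alkynoate A3, which carries the chain.
- Forward key step: [4+2] cycloaddition and loss of methanol should give benzoate A1 with the ether and the chain meta to each other. Ester removal, hydroboration of the terminal alkene and an intramolecular B-alkyl Suzuki–Miyaura coupling onto the ring B bromide (zerovalent palladium, for example Pd(PPh3)4) would then close the macrocycle.
- For: the regiochemistry follows from the polarisation of both partners, and ring A is formed intermolecularly, free of any macrocyclic constraint. On this separation of arene formation from ring closure the alternative is stronger.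
- Against: an alkynoate with an alkyl group on its β-carbon is a slow dienophile and needs temperatures at which a silyl ketene acetal is fragile. A2 and A3 each need a synthesis of several steps. The ring closure is a palladium-mediated sp3–sp2 coupling at high dilution. The ester still has to be removed, so nothing is saved over the decarboxylation used here.
- Comparison: the chosen route takes all carbons from three cheap building blocks, uses no metal-mediated C–C coupling, and closes the large ring by C–O bond formation.

Alternative 2: The two ring B hydroxyls would be traced back to formyl groups, so that C2'–O and C6'–O are made last.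
- Forward key step: the macrocyclic dialdehyde A5 is oxidised with a peracid so that both formyl groups become formates by aryl migration (Dakin-type Baeyer–Villiger oxidation). Mild methanolysis then gives diol A4, and the ring A methyl ether is cleaved afterwards.
- For: two ortho formyl groups activate C1' strongly for displacement of fluoride by a ring A phenoxide. The diaryl ether, the hardest bond of the target, would thus be made by a classical aromatic substitution that is more dependable than addition–elimination on a pyrone. On this point the alternative is stronger.
- Against: the key step forms no skeletal bond and closes no ring. The whole framework, including a meta-substituted ring A with its tether and a ring B carrying fluorine between two formyl groups, has to be assembled beforehand by cross-coupling and directed formylation. Aryl migration must win twice, the second time on a ring that still bears a withdrawing group, where hydride migration to the acid competes. A final demethylation is still needed.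
- Comparison: the chosen route builds ring A and its substitution pattern in the key step, with the ring B oxygens present from the first step, and is shorter.

Alternative 3: Ring A would be cut at C1–C6 and C4–C5, so that C1–C4 come from a cyclobutenone and C5–C6 from an alkyne.
- Forward key step: heating cyclobutenone A7, tethered by twelve methylenes to a silylated aryl alkynyl ether, should open it to a vinylketene. A [2+2] addition to the alkyne, 4π opening and 6π closure (Danheiser benzannulation) would give phenol A6, forming ring A and the macrocycle in one operation. Protodesilylation and demethylation follow.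
- For: no reagent is needed, the meta relation of ether oxygen and hydroxyl is inherent, and two C–C bonds and two rings form at once. In bond economy of the key step this is clearly stronger than the chosen route.
- Against: the first bond-forming event is a ketene–alkyne [2+2] addition that must span a 20-membered ring at high dilution, with a short-lived vinylketene that can dimerise instead. The alkyne is deactivated by silicon on its nucleophilic carbon and by the weakly donating aryloxy group. A7 needs a long synthesis, and two steps remain after the key step.
- Comparison: in the chosen route the only ring that closes in the key step is six-membered, and the macrocycle is closed earlier by a conventional heteroatom substitution.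

Key step: step 8

Remark on the chemistry: the target has no stereocentre and the 20-membered ring is assumed to be conformationally mobile, so atropisomerism is not addressed.

**Route**

Step 1
Reactants: 1 syringaldehyde (4-hydroxy-3,5-dimethoxybenzaldehyde)
Product: 2 3,5-dimethoxy-4-(triisopropylsilyloxy)benzaldehyde
Conditions: TIPSCl (1.2 equiv), imidazole (2.5 equiv), DMF, rt
Reagents that add atoms: triisopropylsilyl chloride, CC(C)[Si](Cl)(C(C)C)C(C)C
Why: O-silylation of an acidic phenol; the bulky silyl ether keeps the phenol from becoming a phenoxide that would deactivate the aldehyde in step 3, survives base and hydrogenation, and later serves as a latent phenoxide.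

Step 2
Reactants: 3 12-bromododecanoic acid
Product: 4 (11-carboxyundecyl)triphenylphosphonium bromide
Conditions: PPh3 (1.05 equiv), MeCN, reflux
Reagents that add atoms: triphenylphosphine, c1ccc(cc1)P(c1ccccc1)c1ccccc1
Why: SN2 quaternisation of the phosphine by a primary bromide; the free acid does not interfere.

Step 3
Reactants: 4 (11-carboxyundecyl)triphenylphosphonium bromide; 2 3,5-dimethoxy-4-(triisopropylsilyloxy)benzaldehyde
Product: 6 (Z)-13-[3,5-dimethoxy-4-(triisopropylsilyloxy)phenyl]tridec-12-enoic acid (Z isomer drawn; any E isomer is carried along), via sodium carboxylate ylide 5 (not isolated)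
Conditions: 4, NaN(SiMe3)2 (2.1 equiv), THF, 0 °C; then 2, −78 °C → rt; 1 M HCl to pH 3
Reagents that add atoms: none
Why: Wittig olefination of a non-stabilised ylide with an aryl aldehyde; two equivalents of base form the carboxylate ylide, and the alkene geometry is irrelevant because the double bond is hydrogenated next.

Step 4
Reactants: 6 (Z)-13-[3,5-dimethoxy-4-(triisopropylsilyloxy)phenyl]tridec-12-enoic acid
Product: 7 13-[3,5-dimethoxy-4-(triisopropylsilyloxy)phenyl]tridecanoic acid
Conditions: H2 (1 atm), 10% Pd/C, EtOAc, rt
Reagents that add atoms: none
Why: heterogeneous hydrogenation of a disubstituted styrene-type alkene; the aryl silyl ether, methyl ethers and acid are inert in a neutral aprotic solvent, and hydrogenating here avoids reducing a pyrone later.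

Step 5
Reactants: 7 13-[3,5-dimethoxy-4-(triisopropylsilyloxy)phenyl]tridecanoic acid; 8 triacetic acid lactone (4-hydroxy-6-methyl-2H-pyran-2-one)
Product: 11 6-{14-[3,5-dimethoxy-4-(triisopropylsilyloxy)phenyl]-2-oxotetradecyl}-4-hydroxy-2H-pyran-2-one, via acyl imidazolide 9 (not isolated), via dilithium dianion 10 (not isolated)
Conditions: (a) 7, carbonyldiimidazole (1.05 equiv), THF, rt; (b) 8 (4 equiv), LiN(iPr)2 (8.2 equiv, commercial solution), THF, −78 → 0 °C; then 9 added at −78 °C, → −20 °C; 1 M HCl
Reagents that add atoms: none
Why: Claisen-type C-acylation of the triacetic acid lactone dianion at its methyl carbon, the last-formed and most nucleophilic site, by an N-acylimidazole; the excess of dianion takes up the imidazole N–H and the acidic methylene of the product, and the silyl ether is inert at low temperature.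

Step 6
Reactants: 11 6-{14-[3,5-dimethoxy-4-(triisopropylsilyloxy)phenyl]-2-oxotetradecyl}-4-hydroxy-2H-pyran-2-one
Product: 12 6-{14-[3,5-dimethoxy-4-(triisopropylsilyloxy)phenyl]-2-oxotetradecyl}-2-oxo-2H-pyran-4-yl 4-methylbenzenesulfonate
Conditions: TsCl (1.1 equiv), Et3N (1.5 equiv), CH2Cl2, 0 °C
Reagents that add atoms: 4-toluenesulfonyl chloride, Cc1ccc(cc1)S(Cl)(=O)=O
Why: O-sulfonylation of a vinylogous acid; the 4-hydroxyl (pKa about 5) is the only group the amine ionises, so the ketone and the silyl ether stay untouched.

Step 7
Reactants: 12 6-{14-[3,5-dimethoxy-4-(triisopropylsilyloxy)phenyl]-2-oxotetradecyl}-2-oxo-2H-pyran-4-yl 4-methylbenzenesulfonate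
Product: 14 22-membered macrocyclic pyrone: 4-aryloxy-2H-pyran-2-one whose 4-oxygen is bound to C1' of a 2',6'-dimethoxyphenyl ring B and whose C6 carries CH2–CO–(CH2)12 ending at ring B C4', via caesium phenoxide 13 (not isolated)
Conditions: CsF (5 equiv), DMF, 60 °C; 12 added by syringe pump to a final concentration of about 1 mM
Reagents that add atoms: none
Why: fluoride cleaves the Si–O bond and the freed phenoxide adds to pyrone C4 and expels tosylate (addition–elimination at a 4-sulfonyloxy-2-pyrone, the intermolecular reaction known for phenoxides with 4-halo and 4-sulfonyloxy pyrones and coumarins); slow release of the nucleophile at high dilution favours the 22-membered ring over oligomers.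

Step 8
Reactants: 14 22-membered macrocyclic pyrone
Product: 16 20-membered macrocyclic benzoic acid: ring A with CO2H on C4 and OH on C1 and the (CH2)12 chain on C3 and the ring B oxygen on C5; ring B 2',6'-dimethoxy with the chain at C4', via ring-opened potassium dioxoenoate 15 (not isolated)
Conditions: KOH (2 M aq, 10 equiv), THF–H2O (1:1), Ar, 0 °C → 40 °C; then 1 M HCl, 0 °C, pH 2
Reagents that add atoms: potassium hydroxide, [K+].[OH-] (its oxygen ends in the carboxyl group)
Why: Hydroxide adds to the lactone carbonyl of 14 and the ring opens to carboxylate 15, an (E)-3-aryloxy-5,7-dioxoalk-2-enoate in which the former ring oxygen is the 5-keto oxygen. Deprotonation of the methylene between the enol ether carbon and the 5-ketone gives a dienolate whose far carbon, the one next to the carboxylate, adds to the 7-ketone; loss of water and enolisation then give the arene, so that ring A bond C3–C4 is formed, the carboxyl stays on C4 and the old pyrone oxygen becomes the C1 hydroxyl. The closest known reaction type is the alkali-induced recyclisation of 6-(2-oxoalkyl)-4-oxygenated 2-pyrones to 6-alkylresorcylic acids; what is new here is only the aryl group on that oxygen and the macrocyclic setting. Ring A closes by a 6-exo-trig aldol at the ketone (enolendo with respect to the dienolate), and the same bond contracts the 22-membered ring to the 20-membered one, so no large ring has to be closed in this step. No stereocentre is formed. Hydroxide must attack the lactone carbonyl and not the aryloxy-bearing C4, which is expected because C4 is the donor-substituted β-carbon of a vinylogous carbonate and is shielded by the two methoxy groups of ring B. Methanol is kept out so that no methoxide can exchange the aryloxy group at C4, and the carboxylate terminus cannot be acylated, which excludes a Claisen closure to an acylphloroglucinol. Acidification is done cold so that the acid can be isolated; any material that loses carbon dioxide early is already 17.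

Step 9
Reactants: 16 20-membered macrocyclic benzoic acid
Product: 17 20-membered macrocyclic phenol with ring B dimethyl ether: ring A C1 OH; C3 chain; C5 O–ring B; ring B 2',6'-dimethoxy
Conditions: DMSO, 140 °C, N2
Reagents that add atoms: none
Why: thermal protodecarboxylation of a 4-hydroxybenzoic acid with two ortho substituents; protonation at the carboxyl-bearing carbon is favoured by the para hydroxyl and the ortho aryloxy group, and loss of carbon dioxide relieves the crowding, as with orsellinic-type acids.

Step 10
Reactants: 17 20-membered macrocyclic phenol with ring B dimethyl ether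
Product: 18 target: 20-membered diaryl ether with OH at ring A C1 and at ring B C2' and C6'
Conditions: BBr3 (6 equiv), CH2Cl2, −78 °C → rt; H2O
Reagents that add atoms: none
Why: Lewis acid cleavage of aryl methyl ethers by bromide attack on the methyl carbon of the boron-complexed ether; the diaryl ether has no sp3 carbon on oxygen and survives.

**Compound list**

1 | syringaldehyde | COc1cc(C=O)cc(OC)c1O | starting material
2 | 3,5-dimethoxy-4-(triisopropylsilyloxy)benzaldehyde | COc1cc(C=O)cc(OC)c1O[Si](C(C)C)(C(C)C)C(C)C | intermediate
3 | 12-bromododecanoic acid | OC(=O)CCCCCCCCCCCBr | starting material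
4 | (11-carboxyundecyl)triphenylphosphonium bromide | OC(=O)CCCCCCCCCCC[P+](c1ccccc1)(c1ccccc1)c1ccccc1.[Br-] | intermediate
5 | sodium 12-(triphenylphosphoranylidene)dodecanoate | [Na+].[O-]C(=O)CCCCCCCCCCC=P(c1ccccc1)(c1ccccc1)c1ccccc1 | intermediate
6 | (Z)-13-[3,5-dimethoxy-4-(triisopropylsilyloxy)phenyl]tridec-12-enoic acid | OC(=O)CCCCCCCCCC/C=C\c1cc(OC)c(O[Si](C(C)C)(C(C)C)C(C)C)c(OC)c1 | intermediate
7 | 13-[3,5-dimethoxy-4-(triisopropylsilyloxy)phenyl]tridecanoic acid | OC(=O)CCCCCCCCCCCCc1cc(OC)c(O[Si](C(C)C)(C(C)C)C(C)C)c(OC)c1 | intermediate
8 | triacetic acid lactone | Cc1cc(O)cc(=O)o1 | starting material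
9 | 1-{13-[3,5-dimethoxy-4-(triisopropylsilyloxy)phenyl]tridecanoyl}imidazole | O=C(n1ccnc1)CCCCCCCCCCCCc1cc(OC)c(O[Si](C(C)C)(C(C)C)C(C)C)c(OC)c1 | intermediate
10 | dilithium salt of the triacetic acid lactone dianion | [Li+].[Li+].[CH2-]c1cc([O-])cc(=O)o1 | intermediate
11 | 6-{14-[3,5-dimethoxy-4-(triisopropylsilyloxy)phenyl]-2-oxotetradecyl}-4-hydroxy-2H-pyran-2-one | O=c1cc(O)cc(o1)CC(=O)CCCCCCCCCCCCc1cc(OC)c(O[Si](C(C)C)(C(C)C)C(C)C)c(OC)c1 | intermediate
12 | 6-{14-[3,5-dimethoxy-4-(triisopropylsilyloxy)phenyl]-2-oxotetradecyl}-2-oxo-2H-pyran-4-yl 4-methylbenzenesulfonate | Cc1ccc(cc1)S(=O)(=O)Oc1cc(=O)oc(c1)CC(=O)CCCCCCCCCCCCc1cc(OC)c(O[Si](C(C)C)(C(C)C)C(C)C)c(OC)c1 | intermediate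
13 | caesium 2,6-dimethoxy-4-{13-oxo-14-[2-oxo-4-(tosyloxy)-2H-pyran-6-yl]tetradecyl}phenoxide | [Cs+].Cc1ccc(cc1)S(=O)(=O)Oc1cc(=O)oc(c1)CC(=O)CCCCCCCCCCCCc1cc(OC)c([O-])c(OC)c1 | intermediate
14 | 22-membered macrocyclic 4-(2,6-dimethoxyaryloxy)-6-(2-oxoalkyl)pyran-2-one | O=c1cc2cc(o1)CC(=O)CCCCCCCCCCCCc1cc(OC)c(O2)c(OC)c1 | intermediate
15 | potassium salt of the macrocyclic (E)-3-aryloxy-5,7-dioxoalk-2-enoic acid | [K+].[O-]C(=O)/C=C1/Oc2c(OC)cc(cc2OC)CCCCCCCCCCCCC(=O)CC(=O)C1 | intermediate
16 | 20-membered macrocyclic 2-aryloxy-4-hydroxy-6-alkylbenzoic acid, ring B dimethyl ether | OC(=O)c1c2cc(O)cc1Oc1c(OC)cc(cc1OC)CCCCCCCCCCCC2 | intermediate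
17 | 20-membered macrocyclic 3-aryloxy-5-alkylphenol, ring B dimethyl ether | Oc1cc2cc(c1)Oc1c(OC)cc(cc1OC)CCCCCCCCCCCC2 | intermediate
18 | target macrocyclic triol | Oc1cc2cc(c1)Oc1c(O)cc(cc1O)CCCCCCCCCCCC2 | target

**Step count and risk**

Total: 10 steps. Longest linear sequence: 9 steps (1 → 2 → 6 → 7 → 11 → 12 → 14 → 16 → 17 → 18; the branch from 3 through 4 is equally long).

Step 8 (key step). The most likely failure is addition of hydroxide to the aryloxy-bearing pyrone carbon with loss of the ring B phenoxide, which would open the macrocycle before ring A forms. The reaction may also stop at the ring-opened diketonate, whose enolate form lowers the reactivity of the 7-ketone, or the 1,3-diketone may be cut by retro-Claisen cleavage.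
Fallback: ring A is built as a cyclohexane-1,3-dione and aromatised, setting out from 7 and returning at 17.
- Reduction of 7 (BH3·SMe2, THF) gives 13-[3,5-dimethoxy-4-(triisopropylsilyloxy)phenyl]tridecan-1-ol F1, and Dess–Martin oxidation gives the corresponding tridecanal F2.
- Wittig olefination with 1-(triphenylphosphoranylidene)propan-2-one gives the (E)-enone F3.
- Michael addition of dimethyl malonate and Claisen closure (NaOMe, MeOH, reflux) give the cyclic keto ester F4, which is not isolated. Hot aqueous NaOH and then HCl saponify, decarboxylate and desilylate it to the 5-substituted cyclohexane-1,3-dione F5 with a free ring B phenol.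
- TsCl and Et3N sulfonylate the acidic dione enol selectively to the enol tosylate F6.
- Cs2CO3 in dilute DMF closes the 20-membered ring by phenoxide addition–elimination to the macrocyclic 3-aryloxycyclohexenone F7.
- Aerobic dehydrogenation (Pd(O2CCF3)2 as divalent palladium catalyst, 2-(dimethylamino)pyridine, TsOH, O2, DMSO, 80 °C) aromatises the enone to 17.

Step 7. Oligomerisation can compete with the 22-membered ring closure. The phenoxide may attack sulfur of the tosylate and transfer the sulfonyl group instead of adding to carbon. Fluoride may also enolise the methylene between pyrone and ketone and slow the substitution.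
Fallback: the ether is made intermolecularly and the ring is closed by a C–C bond, setting out from 7 and 8 and returning at 14.
- Acid 7 is methylated (Me3SiCHN2, MeOH–toluene) to the methyl ester F8.
- Lactone 8 is tosylated (TsCl, Et3N) to 6-methyl-2-oxo-2H-pyran-4-yl 4-methylbenzenesulfonate F9.
- CsF in DMF at normal concentration joins the two by desilylation and addition–elimination to the open-chain aryloxypyrone ester F10.
- LiN(SiMe3)2 (2.2 equiv) in dilute THF at −78 °C deprotonates the pyrone methyl group, and the carbanion closes onto the ester (intramolecular Claisen-type acylation) to give 14 after acidification.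

Step 5. Proton transfer from the α-methylene of the imidazolide or from the liberated imidazole can quench the dianion, and acylation on oxygen or a second acylation can lower the conversion.
Fallback: aldol addition followed by oxidation, setting out from 7 and returning at 11. Acid 7 is taken to the alcohol F1 and the aldehyde F2 as described under step 8. Dianion 10 adds to F2 at −78 °C, where the alkoxide product does not consume further base, to give the racemic 6-(2-hydroxyalkyl)-4-hydroxypyrone F11. Dess–Martin oxidation of the secondary alcohol gives 11.

Step 9. Loss of carbon dioxide may be incomplete at a temperature the electron-rich macrocycle tolerates, with slow decomposition on longer heating.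
Fallback: the uncatalysed ipso-protonation is replaced by a metal-mediated protodecarboxylation through an aryl–silver intermediate (Ag2CO3 as catalyst, AcOH, DMSO, 120 °C), which works best for benzoic acids with two ortho substituents. It sets out from 16 and returns at 17 without a new compound.

**Further compounds**

F1 | step 8 | 13-[3,5-dimethoxy-4-(triisopropylsilyloxy)phenyl]tridecan-1-ol | OCCCCCCCCCCCCCc1cc(OC)c(O[Si](C(C)C)(C(C)C)C(C)C)c(OC)c1
F2 | step 8 | 13-[3,5-dimethoxy-4-(triisopropylsilyloxy)phenyl]tridecanal | O=CCCCCCCCCCCCCc1cc(OC)c(O[Si](C(C)C)(C(C)C)C(C)C)c(OC)c1
F3 | step 8 | (E)-16-[3,5-dimethoxy-4-(triisopropylsilyloxy)phenyl]hexadec-3-en-2-one | CC(=O)/C=C/CCCCCCCCCCCCc1cc(OC)c(O[Si](C(C)C)(C(C)C)C(C)C)c(OC)c1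
F4 | step 8 | methyl 6-{12-[3,5-dimethoxy-4-(triisopropylsilyloxy)phenyl]dodecyl}-2,4-dioxocyclohexane-1-carboxylate (mixture of stereoisomers, not isolated) | COC(=O)C1C(=O)CC(=O)CC1CCCCCCCCCCCCc1cc(OC)c(O[Si](C(C)C)(C(C)C)C(C)C)c(OC)c1
F5 | step 8 | 5-[12-(4-hydroxy-3,5-dimethoxyphenyl)dodecyl]cyclohexane-1,3-dione | O=C1CC(=O)CC(C1)CCCCCCCCCCCCc1cc(OC)c(O)c(OC)c1
F6 | step 8 | 5-[12-(4-hydroxy-3,5-dimethoxyphenyl)dodecyl]-3-oxocyclohex-1-en-1-yl 4-methylbenzenesulfonate (racemic) | Cc1ccc(cc1)S(=O)(=O)OC1=CC(=O)CC(C1)CCCCCCCCCCCCc1cc(OC)c(O)c(OC)c1
F7 | step 8 | 20-membered macrocyclic 3-(2,6-dimethoxyaryloxy)-5-alkylcyclohex-2-en-1-one (racemic) | O=C1C=C2CC(C1)CCCCCCCCCCCCc1cc(OC)c(O2)c(OC)c1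
F8 | step 7 | methyl 13-[3,5-dimethoxy-4-(triisopropylsilyloxy)phenyl]tridecanoate | COC(=O)CCCCCCCCCCCCc1cc(OC)c(O[Si](C(C)C)(C(C)C)C(C)C)c(OC)c1
F9 | step 7 | 6-methyl-2-oxo-2H-pyran-4-yl 4-methylbenzenesulfonate | Cc1cc(OS(=O)(=O)c2ccc(C)cc2)cc(=O)o1
F10 | step 7 | methyl 13-{3,5-dimethoxy-4-[(6-methyl-2-oxo-2H-pyran-4-yl)oxy]phenyl}tridecanoate | COC(=O)CCCCCCCCCCCCc1cc(OC)c(Oc2cc(C)oc(=O)c2)c(OC)c1
F11 | step 5 | 6-{14-[3,5-dimethoxy-4-(triisopropylsilyloxy)phenyl]-2-hydroxytetradecyl}-4-hydroxy-2H-pyran-2-one (racemic) | O=c1cc(O)cc(o1)CC(O)CCCCCCCCCCCCc1cc(OC)c(O[Si](C(C)C)(C(C)C)C(C)C)c(OC)c1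
F0 | step 9 | none | none
A1 | alternative 1 | methyl 4-(4-bromo-2,6-dimethoxyphenoxy)-6-(dodec-11-enyl)-2-hydroxybenzoate | COC(=O)c1c(O)cc(Oc2c(OC)cc(Br)cc2OC)cc1CCCCCCCCCCC=C
A2 | alternative 1 | [3-(4-bromo-2,6-dimethoxyphenoxy)-1-methoxybuta-1,3-dienyloxy]trimethylsilane | C=C(Oc1c(OC)cc(Br)cc1OC)C=C(OC)O[Si](C)(C)C
A3 | alternative 1 | methyl pentadec-14-en-2-ynoate | COC(=O)C#CCCCCCCCCCCC=C
A4 | alternative 2 | macrocyclic ring B diol with ring A methyl ether | COc1cc2cc(c1)Oc1c(O)cc(cc1O)CCCCCCCCCCCC2
A5 | alternative 2 | macrocyclic 2-aryloxyisophthalaldehyde with ring A methyl ether | COc1cc2cc(c1)Oc1c(C=O)cc(cc1C=O)CCCCCCCCCCCC2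
A6 | alternative 3 | macrocyclic diaryl ether with free ring A phenol, trimethylsilyl at C6 and ring B dimethyl ether | Oc1cc2cc(Oc3c(OC)cc(cc3OC)CCCCCCCCCCCC2)c1[Si](C)(C)C
A7 | alternative 3 | 3-{12-[3,5-dimethoxy-4-(trimethylsilylethynyloxy)phenyl]dodecyl}cyclobut-2-en-1-one | O=C1C=C(C1)CCCCCCCCCCCCc1cc(OC)c(OC#C[Si](C)(C)C)c(OC)c1
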